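## Retrosynthetic overview

- Ring A is a 1,2,3,5-tetrasubstituted benzene: the C–OH carbon sits between the C–OMe carbon and the carbon that bears C8, with allyl para to the oxygen. The route rests on this ring: its C–O carbon and its C8-bearing carbon are the two carbons of a siloxyalkyne, and the other four are C3–C6 of a 2-pyrone.
- Target ⇒ desilylation and Stille allylation ⇒ aryl bromide ⇒ (4+2) cycloaddition with loss of CO2, which makes the bonds C(OSi)–C(OMe) and C(C8-bearing)–CH of ring A ⇒ TIPS ynol ether of the anti C7/C8 diad + 5-bromo-3-methoxy-2-pyrone.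
- Ynol ether ⇒ terminal alkyne ⇒ anti homopropargylic alcohol ⇒ veratraldehyde + (R)-but-3-yn-2-yl mesylate; this sets the C7–C8 bond and both stereocenters.
- Pyrone ⇒ 2-bromo-3-(dimethylamino)acrolein (C4–C6) + methyl methoxyacetate (C2, C3 and the methoxy group).
- Ring order: ring B is bought; the pyrone ring is made in step 7 and consumed in step 8, where ring A is formed.

Key step: step 8

Remark on the chemistry: the pyrone carries bromine at C5, the position that becomes the allyl-bearing carbon of ring A. Bromine makes the pyrone an ambiphilic diene that should react with the nucleophilic ynol ether on neutral heating, and it is exchanged for allyl in step 9. No AgNTf2 or Brønsted acid is used in step 8, because a ketenium ion formed from this ynol ether lies four atoms from electron-rich ring B and would be expected to close onto it.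

Assumption: C7 is the carbinol carbon and C8 the methyl-bearing carbon; the target is the (7S,8S) isomer read from the SMILES. The four starting materials are taken as commercial.

## Route

Step 1
Reactants: 1 (R)-but-3-yn-2-ol
Product: 2 (R)-but-3-yn-2-yl methanesulfonate
Conditions: MsCl, Et3N, CH2Cl2, −78 → 0 °C
Reagents that add atoms: methanesulfonyl chloride, CS(=O)(=O)Cl
Why: O-sulfonylation of a secondary alcohol does not touch the stereocenter, so the (R) configuration is carried into the mesylate.

Step 2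
Reactants: 2 (R)-but-3-yn-2-yl methanesulfonate; 3 veratraldehyde
Product: 5 (1S,2S)-1-(3,4-dimethoxyphenyl)-2-methylbut-3-yn-1-ol, via allenylzinc 4 (not isolated)
Conditions: Pd(OAc)2 (5 mol%), PPh3 (5 mol%), Et2Zn (3 equiv), THF, −78 → −20 °C; aq NH4Cl
Reagents that add atoms: none
Why: Marshall propargylation, in which zerovalent palladium opens the mesylate by anti SN2′ displacement, Et2Zn transmetalates to the (P)-allenylzinc, and this adds to the aldehyde through a cyclic SE2′ transition state, so that C8 is set with net inversion of the mesylate carbon and C7 by the anti arrangement in which the aryl group avoids the allenyl methyl group.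

Step 3
Reactants: 5 (1S,2S)-1-(3,4-dimethoxyphenyl)-2-methylbut-3-yn-1-ol
Product: 6 tert-butyl{[(1S,2S)-1-(3,4-dimethoxyphenyl)-2-methylbut-3-yn-1-yl]oxy}dimethylsilane
Conditions: TBSCl, imidazole, DMF, rt
Reagents that add atoms: tert-butyldimethylsilyl chloride, CC(C)(C)[Si](C)(C)Cl
Why: Silyl ether formation under mildly basic conditions masks the benzylic alcohol without ionising the electron-rich benzylic C–O bond, so C7 is untouched.

Step 4
Reactants: 6 tert-butyl{[(1S,2S)-1-(3,4-dimethoxyphenyl)-2-methylbut-3-yn-1-yl]oxy}dimethylsilane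
Product: 9 tert-butyl{[(1S,2S)-1-(3,4-dimethoxyphenyl)-2-methyl-4-[(triisopropylsilyl)oxy]but-3-yn-1-yl]oxy}dimethylsilane, via lithium acetylide 7 (not isolated), via lithium ynolate 8 (not isolated)
Conditions: n-BuLi, THF, −78 °C; t-BuOOLi (from t-BuOOH and LiN(SiMe3)2), −78 → 0 °C; i-Pr3SiOTf, −78 → 0 °C
Reagents that add atoms: tert-butyl hydroperoxide, CC(C)(C)OO; triisopropylsilyl trifluoromethanesulfonate, CC(C)[Si](C(C)C)(C(C)C)OS(=O)(=O)C(F)(F)F
Why: Oxygenation of a lithium acetylide with lithium tert-butyl peroxide gives the ynolate, which the bulky silyl triflate traps on oxygen (the standard preparation of triisopropylsilyl ynol ethers); only the terminal C–H is deprotonated, so C8 is not epimerised.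

Step 5
Reactants: 10 (E)-3-(dimethylamino)acrolein
Product: 11 (Z)-2-bromo-3-(dimethylamino)acrolein
Conditions: NBS, CH2Cl2, 0 °C → rt
Reagents that add atoms: N-bromosuccinimide, O=C1CCC(=O)N1Br
Why: Electrophilic α-bromination of a vinylogous formamide occurs at its nucleophilic enamine β-carbon, which is C2 of the acrolein.

Step 6
Reactants: 11 (Z)-2-bromo-3-(dimethylamino)acrolein; 12 methyl methoxyacetate
Product: 15 methyl 4-bromo-2-methoxy-5-oxopent-3-enoate, via lithium enolate 13 (not isolated), via lithium aldolate 14 (not isolated)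
Conditions: LiN(i-Pr)2, 12, THF, −78 °C; then 11, −78 → 0 °C; 1 M HCl, THF, rt
Reagents that add atoms: water, O
Why: Aldol addition of the α-methoxy ester enolate to the formyl group of the vinylogous formamide, then acid-induced ionisation of the γ-amino allylic alcohol and hydrolysis of the resulting vinylogous iminium ion, moves the carbonyl to the former enamine carbon (1,3-carbonyl transposition of an enaminone); the new stereocenter and alkene geometry need no control because step 7 erases both.

Step 7
Reactants: 15 methyl 4-bromo-2-methoxy-5-oxopent-3-enoate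
Product: 16 5-bromo-3-methoxy-2H-pyran-2-one
Conditions: p-TsOH·H2O (10 mol%), PhMe, 80 °C
Reagents that add atoms: none
Why: Acid-catalysed enolisation to the 5-hydroxy-2,4-dienoate and lactonisation with loss of methanol (enol-lactonisation to a 2-pyrone) should be driven by formation of the conjugated pyrone, and the alkene geometries equilibrate through the enal and dienol tautomers.

Step 8
Reactants: 9 tert-butyl{[(1S,2S)-1-(3,4-dimethoxyphenyl)-2-methyl-4-[(triisopropylsilyl)oxy]but-3-yn-1-yl]oxy}dimethylsilane; 16 5-bromo-3-methoxy-2H-pyran-2-one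
Product: 18 {4-bromo-2-[(1S,2S)-1-[(tert-butyldimethylsilyl)oxy]-1-(3,4-dimethoxyphenyl)propan-2-yl]-6-methoxyphenoxy}triisopropylsilane, via bridged lactone 17 (not isolated)
Conditions: 16 (1.5 equiv), 2,6-di-tert-butylpyridine (10 mol%), PhMe, 100 °C, sealed tube
Reagents that add atoms: none
Why: Inverse-demand Diels–Alder reaction followed by cycloreversion: the nucleophilic alkyne carbon that carries C8 attacks C6 of the pyrone, the silyloxy-stabilised, ketenium-like carbon closes on C3, and the bridged lactone 17 loses CO2 by retro-(4+2) reaction and aromatises irreversibly. The closest known reactions are the benzannulation of siloxyalkynes with 2-pyrones and the thermal cycloaddition of 5-bromo-2-pyrones, which are ambiphilic dienes, with enol ethers. Ring A closes as a six-membered carbocycle by an asynchronous (4+2) closure that joins the pyrone termini C3 and C6 to the two alkyne carbons. No new stereocenter remains, since the two bridgehead centers of 17 vanish with CO2, and C7 and C8 are spectators in the neutral, aprotic medium. The step needs regioselectivity, which should follow from the match of the polarised ynol ether with the acceptor terminus C6, so that the silyloxy group ends next to methoxy and para to bromine with the side chain ortho. Bromine lowers the diene LUMO so that heat alone should suffice, and the hindered base removes traces of acid that would trigger Friedel–Crafts closure of the ynol ether onto ring B.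

Step 9
Reactants: 18 {4-bromo-2-[(1S,2S)-1-[(tert-butyldimethylsilyl)oxy]-1-(3,4-dimethoxyphenyl)propan-2-yl]-6-methoxyphenoxy}triisopropylsilane
Product: 19 {4-allyl-2-[(1S,2S)-1-[(tert-butyldimethylsilyl)oxy]-1-(3,4-dimethoxyphenyl)propan-2-yl]-6-methoxyphenoxy}triisopropylsilane
Conditions: Bu3SnCH2CH=CH2 (1.5 equiv), Pd(PPh3)4 (5 mol%), PhMe, 100 °C
Reagents that add atoms: allyltributylstannane, C=CC[Sn](CCCC)(CCCC)CCCC
Why: Stille coupling (oxidative addition of zerovalent palladium into the unhindered aryl–Br bond, allyl transfer from tin, reductive elimination) proceeds under neutral conditions that leave both silyl ethers and both stereocenters alone.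

Step 10
Reactants: 19 {4-allyl-2-[(1S,2S)-1-[(tert-butyldimethylsilyl)oxy]-1-(3,4-dimethoxyphenyl)propan-2-yl]-6-methoxyphenoxy}triisopropylsilane
Product: 20 4-allyl-2-[(1S,2S)-1-(3,4-dimethoxyphenyl)-1-hydroxypropan-2-yl]-6-methoxyphenol (CNP0176583.1)
Conditions: n-Bu4NF (3 equiv), THF, 0 °C → rt; aq NH4Cl
Reagents that add atoms: none
Why: Fluoride cleaves the aryl and the alkyl Si–O bonds (global desilylation) under non-acidic conditions, so the free phenol and benzylic carbinol are not exposed to acid that could ionise C7.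

## Compound list

1 | (R)-but-3-yn-2-ol | C#C[C@@H](C)O | starting material
2 | (R)-but-3-yn-2-yl methanesulfonate | C#C[C@@H](C)OS(C)(=O)=O | intermediate
3 | veratraldehyde (3,4-dimethoxybenzaldehyde) | COc1ccc(C=O)cc1OC | starting material
4 | [(P)-buta-1,2-dien-1-yl](ethyl)zinc (aS allene axis) | CC[Zn]C([H])=[C@@]=C([H])C | intermediate (not isolated)
5 | (1S,2S)-1-(3,4-dimethoxyphenyl)-2-methylbut-3-yn-1-ol | C#C[C@H](C)[C@H](O)c1ccc(OC)c(OC)c1 | intermediate
6 | tert-butyl{[(1S,2S)-1-(3,4-dimethoxyphenyl)-2-methylbut-3-yn-1-yl]oxy}dimethylsilane | C#C[C@H](C)[C@H](O[Si](C)(C)C(C)(C)C)c1ccc(OC)c(OC)c1 | intermediate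
7 | lithium acetylide of 6 | [Li]C#C[C@H](C)[C@H](O[Si](C)(C)C(C)(C)C)c1ccc(OC)c(OC)c1 | intermediate (not isolated)
8 | lithium ynolate, lithium (3S,4S)-4-[(tert-butyldimethylsilyl)oxy]-4-(3,4-dimethoxyphenyl)-3-methylbut-1-yn-1-olate | [Li]OC#C[C@H](C)[C@H](O[Si](C)(C)C(C)(C)C)c1ccc(OC)c(OC)c1 | intermediate (not isolated)
9 | tert-butyl{[(1S,2S)-1-(3,4-dimethoxyphenyl)-2-methyl-4-[(triisopropylsilyl)oxy]but-3-yn-1-yl]oxy}dimethylsilane | CC(C)[Si](OC#C[C@H](C)[C@H](O[Si](C)(C)C(C)(C)C)c1ccc(OC)c(OC)c1)(C(C)C)C(C)C | intermediate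
10 | (E)-3-(dimethylamino)acrolein | CN(C)/C=C/C=O | starting material
11 | (Z)-2-bromo-3-(dimethylamino)acrolein | CN(C)/C=C(\Br)C=O | intermediate
12 | methyl methoxyacetate | COCC(=O)OC | starting material
13 | lithium enolate of methyl methoxyacetate | COC=C(O[Li])OC | intermediate (not isolated)
14 | lithium aldolate, lithium alkoxide of methyl 4-bromo-5-(dimethylamino)-3-hydroxy-2-methoxypent-4-enoate (diastereomer mixture) | CN(C)C=C(Br)C(O[Li])C(OC)C(=O)OC | intermediate (not isolated)
15 | methyl 4-bromo-2-methoxy-5-oxopent-3-enoate (racemic, alkene isomers) | COC(=O)C(OC)C=C(Br)C=O | intermediate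
16 | 5-bromo-3-methoxy-2H-pyran-2-one | COC1=CC(Br)=COC1=O | intermediate
17 | bridged lactone, 7-bromo-6-{(1S,2S)-1-[(tert-butyldimethylsilyl)oxy]-1-(3,4-dimethoxyphenyl)propan-2-yl}-4-methoxy-5-[(triisopropylsilyl)oxy]-2-oxabicyclo[2.2.2]octa-5,7-dien-3-one (bridgehead diastereomers) | COC12C=C(Br)C(OC1=O)C([C@H](C)[C@H](O[Si](C)(C)C(C)(C)C)c1ccc(OC)c(OC)c1)=C2O[Si](C(C)C)(C(C)C)C(C)C | intermediate (not isolated)
18 | {4-bromo-2-[(1S,2S)-1-[(tert-butyldimethylsilyl)oxy]-1-(3,4-dimethoxyphenyl)propan-2-yl]-6-methoxyphenoxy}triisopropylsilane | Brc1cc(OC)c(O[Si](C(C)C)(C(C)C)C(C)C)c([C@H](C)[C@H](O[Si](C)(C)C(C)(C)C)c2ccc(OC)c(OC)c2)c1 | intermediate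
19 | {4-allyl-2-[(1S,2S)-1-[(tert-butyldimethylsilyl)oxy]-1-(3,4-dimethoxyphenyl)propan-2-yl]-6-methoxyphenoxy}triisopropylsilane | C=CCc1cc(OC)c(O[Si](C(C)C)(C(C)C)C(C)C)c([C@H](C)[C@H](O[Si](C)(C)C(C)(C)C)c2ccc(OC)c(OC)c2)c1 | intermediate
20 | 4-allyl-2-[(1S,2S)-1-(3,4-dimethoxyphenyl)-1-hydroxypropan-2-yl]-6-methoxyphenol | C=CCc1cc(OC)c(O)c([C@H](C)[C@H](O)c2ccc(OC)c(OC)c2)c1 | target

## Step count and risks

Total step count: 10. Longest linear sequence: 7 (steps 1–4, then 8–10); the pyrone branch is steps 5–7.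

Steps most likely to fail:

1. Step 8. The cycloaddition may stall because the methoxy donor on the pyrone weakens the donor–acceptor match with the ynol ether, and on prolonged heating the ynol ether may isomerise to a silylketene by 1,3-silyl shift.
   Fallback (reversed electron demand, then oxidation of a formyl group to the phenol oxygen): it sets out from 6 and 16. Deprotonation of 6 with n-BuLi and formylation with DMF would give (4S,5S)-5-[(tert-butyldimethylsilyl)oxy]-5-(3,4-dimethoxyphenyl)-4-methylpent-2-ynal F1. Heated with 16 in toluene, this acceptor alkyne should add to the pyrone, now acting as the electron-rich diene, with the same orientation (formyl-bearing carbon to C3, C8-bearing carbon to C6). This gives the bridged lactone 7-bromo-6-{(1S,2S)-1-[(tert-butyldimethylsilyl)oxy]-1-(3,4-dimethoxyphenyl)propan-2-yl}-4-methoxy-3-oxo-2-oxabicyclo[2.2.2]octa-5,7-diene-5-carbaldehyde F2, which loses CO2 to 4-bromo-2-{(1S,2S)-1-[(tert-butyldimethylsilyl)oxy]-1-(3,4-dimethoxyphenyl)propan-2-yl}-6-methoxybenzaldehyde F3. Baeyer–Villiger oxidation with mCPBA, with aryl migration favoured by the ortho methoxy group, would give 4-bromo-2-{(1S,2S)-1-[(tert-butyldimethylsilyl)oxy]-1-(3,4-dimethoxyphenyl)propan-2-yl}-6-methoxyphenyl formate F4. K2CO3 in MeOH would free 4-bromo-2-{(1S,2S)-1-[(tert-butyldimethylsilyl)oxy]-1-(3,4-dimethoxyphenyl)propan-2-yl}-6-methoxyphenol F5. Silylation with i-Pr3SiOTf and 2,6-lutidine comes back to the route at 18.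

2. Step 2. The allenylzinc may racemise before the slow, electron-rich aldehyde traps it, and the anti preference may be modest for an aromatic aldehyde, so enantiomeric and diastereomeric purity may erode.
   Fallback (reagent-controlled crotylboration, then alkene-to-alkyne conversion): it sets out from 3. Brown crotylboration with the (E)-crotylborane made from (E)-but-2-ene, KOt-Bu, n-BuLi, (−)-Ipc2BOMe and BF3·OEt2, followed by NaOH/H2O2 work-up, should give (1S,2S)-1-(3,4-dimethoxyphenyl)-2-methylbut-3-en-1-ol F6. TBSCl and imidazole would give tert-butyl{[(1S,2S)-1-(3,4-dimethoxyphenyl)-2-methylbut-3-en-1-yl]oxy}dimethylsilane F7. Lemieux–Johnson cleavage (OsO4 cat., NaIO4, 2,6-lutidine, dioxane–water) would give (2R,3S)-3-[(tert-butyldimethylsilyl)oxy]-3-(3,4-dimethoxyphenyl)-2-methylpropanal F8. Ohira–Bestmann homologation (dimethyl (1-diazo-2-oxopropyl)phosphonate, K2CO3, MeOH, 0 °C) comes back to the route at 6.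

3. Step 6. The ester enolate may self-condense or the bromo enal may decompose during the acidic hydrolysis, so the transposed enal ester may not be obtained cleanly.
   Fallback (olefination in place of aldol addition and transposition): it sets out from 11. Horner–Wadsworth–Emmons reaction with methyl 2-(dimethoxyphosphoryl)-2-methoxyacetate (NaH, THF, 0 → 50 °C) would give the push–pull diene methyl 4-bromo-5-(dimethylamino)-2-methoxypenta-2,4-dienoate F9. Warming in AcOH with aqueous HCl (60 °C) should hydrolyse the enamine, equilibrate the alkene geometry and lactonise, and comes back to the route at 16.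

## Further compounds

F1 | step 8 | (4S,5S)-5-[(tert-butyldimethylsilyl)oxy]-5-(3,4-dimethoxyphenyl)-4-methylpent-2-ynal | O=CC#C[C@H](C)[C@H](O[Si](C)(C)C(C)(C)C)c1ccc(OC)c(OC)c1
F2 | step 8 | 7-bromo-6-{(1S,2S)-1-[(tert-butyldimethylsilyl)oxy]-1-(3,4-dimethoxyphenyl)propan-2-yl}-4-methoxy-3-oxo-2-oxabicyclo[2.2.2]octa-5,7-diene-5-carbaldehyde | COC12C=C(Br)C(OC1=O)C([C@H](C)[C@H](O[Si](C)(C)C(C)(C)C)c1ccc(OC)c(OC)c1)=C2C=O
F3 | step 8 | 4-bromo-2-{(1S,2S)-1-[(tert-butyldimethylsilyl)oxy]-1-(3,4-dimethoxyphenyl)propan-2-yl}-6-methoxybenzaldehyde | O=Cc1c(OC)cc(Br)cc1[C@H](C)[C@H](O[Si](C)(C)C(C)(C)C)c1ccc(OC)c(OC)c1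
F4 | step 8 | 4-bromo-2-{(1S,2S)-1-[(tert-butyldimethylsilyl)oxy]-1-(3,4-dimethoxyphenyl)propan-2-yl}-6-methoxyphenyl formate | O=COc1c(OC)cc(Br)cc1[C@H](C)[C@H](O[Si](C)(C)C(C)(C)C)c1ccc(OC)c(OC)c1
F5 | step 8 | 4-bromo-2-{(1S,2S)-1-[(tert-butyldimethylsilyl)oxy]-1-(3,4-dimethoxyphenyl)propan-2-yl}-6-methoxyphenol | Oc1c(OC)cc(Br)cc1[C@H](C)[C@H](O[Si](C)(C)C(C)(C)C)c1ccc(OC)c(OC)c1
F6 | step 2 | (1S,2S)-1-(3,4-dimethoxyphenyl)-2-methylbut-3-en-1-ol | C=C[C@H](C)[C@H](O)c1ccc(OC)c(OC)c1
F7 | step 2 | tert-butyl{[(1S,2S)-1-(3,4-dimethoxyphenyl)-2-methylbut-3-en-1-yl]oxy}dimethylsilane | C=C[C@H](C)[C@H](O[Si](C)(C)C(C)(C)C)c1ccc(OC)c(OC)c1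
F8 | step 2 | (2R,3S)-3-[(tert-butyldimethylsilyl)oxy]-3-(3,4-dimethoxyphenyl)-2-methylpropanal | O=C[C@H](C)[C@H](O[Si](C)(C)C(C)(C)C)c1ccc(OC)c(OC)c1
F9 | step 6 | methyl 4-bromo-5-(dimethylamino)-2-methoxypenta-2,4-dienoate | COC(=O)C(OC)=CC(Br)=CN(C)C
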